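The six-membered ring (C1 ketone, C2 amide-bearing carbon, C3, quaternary carbinol C4, carbinol C5, C6) is treated as a p-quinol that has added water across C5=C6 under guidance of the C4 hydroxyl. The quinol ring is assembled from two acyclic three-carbon pieces: an N-benzhydryl 1-azadiene (C2–C4) and 3-methoxyacryloyl chloride (C5–C6–C1). In one operation the 2-azaallyl anion is C-acylated (C1–C2) and the resulting trienolate closes by 6π-electrocyclisation with loss of methoxide (C4–C5), exploiting the 1,4-relationship of the C1 carbonyl and the C4 carbinol; a chiral benzylic ether on the C4 oxygen controls the quaternary centre. Amide formation, boron-tethered hydration and a Stille coupling finish the route.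

Key step: step 4

Ring numbering used in names and text: C1 ketone carbon, C2 amide-bearing carbon, C3 vinylic CH, C4 quaternary carbinol, C5 secondary carbinol, C6 methylene.
Assumption: the 1-(4-methoxyphenyl)ethyl ether is taken to shield one C4 face, with the face chosen by the enantiomer of the alcohol so as to lead to (4R)-10; the C4 epimers are diastereomers that chromatography should separate.

Step 1
Reactants: 1 1,4-bis(trimethylsilyl)buta-1,3-diyne
Product: 2 5-(trimethylsilyl)penta-2,4-diynal
Conditions: MeLi·LiBr (1 equiv), THF, 23 °C; DMF, −78 to 0 °C; cold 1 M HCl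
Reagents that add atoms: N,N-dimethylformamide CN(C)C=O
Why: Methyllithium removes one silyl group selectively and the lithium diynide is formylated by DMF (formylation of an alkynyllithium), with no stereocentre involved.

Step 2
Reactants: 2 5-(trimethylsilyl)penta-2,4-diynal; 3 1-(4-methoxyphenyl)ethan-1-ol (the enantiomer that gives (4R)-10 in step 4)
Product: 4 (2E)-3-[1-(4-methoxyphenyl)ethoxy]-5-(trimethylsilyl)pent-2-en-4-ynal
Conditions: cat. PMe3, CH2Cl2, −20 to 0 °C
Reagents that add atoms: none
Why: Nucleophile-catalysed oxa-Michael addition of the alcohol to the ynal β-carbon (the future C4) should give the thermodynamically preferred (E)-β-alkoxy enal, the carbinol centre of 3 being untouched.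

Step 3
Reactants: 4 (2E)-3-[1-(4-methoxyphenyl)ethoxy]-5-(trimethylsilyl)pent-2-en-4-ynal; 5 1,1-diphenylmethanamine
Product: 6 (1E,2E)-N-(diphenylmethyl)-3-[1-(4-methoxyphenyl)ethoxy]-5-(trimethylsilyl)pent-2-en-4-yn-1-imine
Conditions: MgSO4, CH2Cl2, 0 to 23 °C
Reagents that add atoms: none
Why: Condensation of the aldehyde with the primary amine (imine formation) should give the (E)-aldimine faster than attack at the fully substituted β-carbon, and no new stereocentre arises.

Step 4
Reactants: 6 (1E,2E)-N-(diphenylmethyl)-3-[1-(4-methoxyphenyl)ethoxy]-5-(trimethylsilyl)pent-2-en-4-yn-1-imine; 7 (2E)-3-methoxyprop-2-enoyl chloride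
Product: 10 (4R)-2-[(diphenylmethylidene)amino]-4-[1-(4-methoxyphenyl)ethoxy]-4-[(trimethylsilyl)ethynyl]cyclohexa-2,5-dien-1-one, via C-acylated dienynone 8 (not isolated), via methoxy cyclohexenone enolate 9 (not isolated)
Conditions: LiN(SiMe3)2 (2.1 equiv), THF, −78 °C; 7, −78 °C; then 23 °C, 0.02 M; aq. NH4Cl
Reagents that add atoms: none
Why: Proposed new method: LiN(SiMe3)2 removes the benzhydryl proton of 6 to give a 2-azaallyl anion that is C-acylated at C2 by 7 (bond C1–C2), and the second equivalent of base turns ketone 8 into a 3-oxido-hexatriene (C5=C6–C1(O−)=C2–C3=C4) that closes by thermal disrotatory 6π-electrocyclisation (equivalently a 6-endo-trig vinylogous Michael addition) to form C4–C5, after which enolate 9 expels methoxide (E1cB) to give the cross-conjugated dienone. The closest known reactions are the C-acylation of benzophenone-imine-type (2-azaallyl) anions with acid chlorides, carba-[3+3] annulations by condensation and 6π-electrocyclisation, and addition–elimination of carbanions on β-alkoxy enones. The carbocycle closes in the 6π (6-endo) mode because attack through C2 or the enolate oxygen would give four-membered rings and attack through the diphenyl-substituted terminus is sterically disfavoured. The only stereocentre that survives, quaternary C4, is set by the 1-(4-methoxyphenyl)ethoxy group that sits on the reacting enol-ether carbon and shields one of its faces, as chiral enol ethers do in pericyclic additions, and the C4 epimer is a diastereomer that chromatography should remove. The step needs C- rather than N-acylation and ring closure faster than oligomerisation, which the soft delocalised anion, the vinylogous acid chloride and dilution on warming should secure.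

Step 5
Reactants: 11 hex-1-ene
Product: 13 (4S)-4-methyloct-1-ene, via methylhexylalane 12 (not isolated)
Conditions: Me3Al, cat. (+)-bis(1-neomenthylindenyl)zirconium dichloride, methylaluminoxane, CH2Cl2, 0 °C; then bromoethene, Zn(OTf)2, cat. PdCl2(DPEphos), DMF, 23 °C
Reagents that add atoms: trimethylaluminium C[Al](C)C; bromoethene C=CBr
Why: Zirconium-catalysed asymmetric carboalumination (ZACA) adds methyl and aluminium across the terminal alkene with the (+)-catalyst setting the methyl-bearing centre, and the alkylalane is vinylated in the same flask by a zinc-assisted Negishi coupling.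

Step 6
Reactants: 13 (4S)-4-methyloct-1-ene
Product: 15 (2R,4S)-2,4-dimethyloctan-1-ol, via dimethyloctylalane 14 (not isolated)
Conditions: Me3Al, cat. (−)-bis(1-neomenthylindenyl)zirconium dichloride, methylaluminoxane, CH2Cl2, 0 °C; then O2
Reagents that add atoms: trimethylaluminium C[Al](C)C; dioxygen O=O
Why: A second ZACA reaction, now under control of the (−)-catalyst, sets C2, and oxidation of the carbon–aluminium bond with retention should give the alcohol.

Step 7
Reactants: 15 (2R,4S)-2,4-dimethyloctan-1-ol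
Product: 17 ethyl (2E,4R,6S)-4,6-dimethyldec-2-enoate, via aldehyde 16 (not isolated)
Conditions: PhI(OAc)2, cat. TEMPO, CH2Cl2, 23 °C; then Ph3P=CHCO2Et, 23 °C
Reagents that add atoms: ethyl 2-(triphenyl-λ5-phosphanylidene)acetate CCOC(=O)C=P(c1ccccc1)(c1ccccc1)c1ccccc1
Why: TEMPO oxidation gives the α-branched aldehyde without epimerisation and the stabilised ylide converts it at once into the (E)-enoate (Wittig reaction).

Step 8
Reactants: 17 ethyl (2E,4R,6S)-4,6-dimethyldec-2-enoate
Product: 18 (2E,4R,6S)-4,6-dimethyldec-2-enoic acid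
Conditions: LiOH, THF–H2O, 23 °C; 1 M HCl
Reagents that add atoms: lithium hydroxide [Li+].[OH-]
Why: Ester saponification should proceed without touching the alkene geometry or the two stereocentres.

Step 9
Reactants: 10 (4R)-2-[(diphenylmethylidene)amino]-4-[1-(4-methoxyphenyl)ethoxy]-4-[(trimethylsilyl)ethynyl]cyclohexa-2,5-dien-1-one; 18 (2E,4R,6S)-4,6-dimethyldec-2-enoic acid
Product: 21 (2E,4R,6S)-N-{(3R)-3-[1-(4-methoxyphenyl)ethoxy]-6-oxo-3-[(trimethylsilyl)ethynyl]cyclohexa-1,4-dien-1-yl}-4,6-dimethyldec-2-enamide, via acid chloride 19 (not isolated), via aminodienone 20 (not isolated)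
Conditions: 18, (COCl)2, cat. DMF, CH2Cl2, 0 °C; 10, 1 M citric acid, THF, 23 °C; then combined, pyridine, CH2Cl2, 0 to 23 °C
Reagents that add atoms: none
Why: Mild acid hydrolyses the N-diphenylmethylidene enamine to the 2-aminodienone, which is N-acylated by the acid chloride (amide formation) without touching C4.

Step 10
Reactants: 21 (2E,4R,6S)-N-{(3R)-3-[1-(4-methoxyphenyl)ethoxy]-6-oxo-3-[(trimethylsilyl)ethynyl]cyclohexa-1,4-dien-1-yl}-4,6-dimethyldec-2-enamide
Product: 22 (2E,4R,6S)-N-{(3R)-3-ethynyl-3-[1-(4-methoxyphenyl)ethoxy]-6-oxocyclohexa-1,4-dien-1-yl}-4,6-dimethyldec-2-enamide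
Conditions: Bu4NF, AcOH, THF, 0 °C
Reagents that add atoms: none
Why: Buffered fluoride cleaves the alkynyl–silicon bond (protodesilylation) without base-mediated addition to the dienone.

Step 11
Reactants: 22 (2E,4R,6S)-N-{(3R)-3-ethynyl-3-[1-(4-methoxyphenyl)ethoxy]-6-oxocyclohexa-1,4-dien-1-yl}-4,6-dimethyldec-2-enamide
Product: 23 (2E,4R,6S)-N-[(3R)-3-ethynyl-3-hydroxy-6-oxocyclohexa-1,4-dien-1-yl]-4,6-dimethyldec-2-enamide
Conditions: DDQ, CH2Cl2–pH 7 buffer, 0 to 23 °C
Reagents that add atoms: none
Why: Oxidative cleavage of the electron-rich 1-(4-methoxyphenyl)ethyl ether, as for a PMB ether, should free the tertiary alcohol and leave C4 unchanged.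

Step 12
Reactants: 23 (2E,4R,6S)-N-[(3R)-3-ethynyl-3-hydroxy-6-oxocyclohexa-1,4-dien-1-yl]-4,6-dimethyldec-2-enamide
Product: 25 (2E,4R,6S)-N-[(3R,4R)-3-ethynyl-3,4-dihydroxy-6-oxocyclohex-1-en-1-yl]-4,6-dimethyldec-2-enamide, via phenylboronate 24 (not isolated)
Conditions: PhB(OH)2, cat. Et3N, 4 Å MS, CH2Cl2, 23 °C; then pinacol, 23 °C
Reagents that add atoms: phenylboronic acid OB(O)c1ccccc1
Why: The C4 hydroxyl forms a boronic hemiester that delivers its B–OH oxygen intramolecularly to C5 of the unsubstituted enone arm (boronic-acid-mediated oxa-Michael addition), so the new C5–O bond must be cis to the C4–O bond, while the amide-bearing arm is the poorer acceptor and C3 should not react.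

Step 13
Reactants: 25 (2E,4R,6S)-N-[(3R,4R)-3-ethynyl-3,4-dihydroxy-6-oxocyclohex-1-en-1-yl]-4,6-dimethyldec-2-enamide
Product: 26 (2E,4R,6S)-N-{(3R,4R)-3,4-dihydroxy-6-oxo-3-[(E)-2-(tributylstannyl)ethenyl]cyclohex-1-en-1-yl}-4,6-dimethyldec-2-enamide
Conditions: Bu3SnH, cat. PdCl2(PPh3)2, THF, 0 °C
Reagents that add atoms: tributylstannane CCCC[SnH](CCCC)CCCC
Why: Palladium-catalysed syn-hydrostannation of the terminal alkyne should place tin on the unhindered terminus and give the (E)-vinylstannane.

Step 14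
Reactants: 27 cyclopentane-1,3-dione
Product: 28 2-(hydroxyimino)cyclopentane-1,3-dione
Conditions: NaNO2, AcOH–H2O, 0 °C
Reagents that add atoms: sodium nitrite [Na+].[O-]N=O
Why: Nitrosation of the acidic C2 methylene of the 1,3-dione gives the oxime.

Step 15
Reactants: 28 2-(hydroxyimino)cyclopentane-1,3-dione
Product: 29 2-amino-3-hydroxycyclopent-2-en-1-one hydrochloride
Conditions: H2, Pd on carbon, HCl, MeOH, 23 °C
Reagents that add atoms: hydrogen chloride Cl
Why: Catalytic hydrogenation reduces the oxime to the amine, which should be isolated as the stable enol hydrochloride.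

Step 16
Reactants: 30 potassium (1E,3E)-5-oxopenta-1,3-dien-1-olate
Product: 31 (2E,4E)-5-bromopenta-2,4-dienal
Conditions: PPh3, Br2, CH2Cl2, 0 to 23 °C
Reagents that add atoms: bromine BrBr
Why: The enolate oxygen is activated as an oxyphosphonium ion and replaced by bromide (addition–elimination on the vinylogous formyl system), which should give the thermodynamic (E,E)-bromodienal.

Step 17
Reactants: 31 (2E,4E)-5-bromopenta-2,4-dienal
Product: 32 (2E,4E)-5-bromopenta-2,4-dienoic acid
Conditions: NaClO2, NaH2PO4, 2-methylbut-2-ene, tBuOH–H2O, 23 °C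
Reagents that add atoms: sodium chlorite [Na+].[O-]Cl=O
Why: Pinnick oxidation converts the enal into the acid without touching the bromodiene.

Step 18
Reactants: 32 (2E,4E)-5-bromopenta-2,4-dienoic acid; 29 2-amino-3-hydroxycyclopent-2-en-1-one hydrochloride
Product: 34 (2E,4E)-5-bromo-N-(2-hydroxy-5-oxocyclopent-1-en-1-yl)penta-2,4-dienamide, via acid chloride 33 (not isolated)
Conditions: (COCl)2, cat. DMF, CH2Cl2, 0 °C; then 29, pyridine, 0 to 23 °C
Reagents that add atoms: none
Why: The acid chloride acylates the amine nitrogen, which is more nucleophilic than the enol oxygen (amide formation).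

Step 19
Reactants: 26 (2E,4R,6S)-N-{(3R,4R)-3,4-dihydroxy-6-oxo-3-[(E)-2-(tributylstannyl)ethenyl]cyclohex-1-en-1-yl}-4,6-dimethyldec-2-enamide; 34 (2E,4E)-5-bromo-N-(2-hydroxy-5-oxocyclopent-1-en-1-yl)penta-2,4-dienamide
Product: 35 (2E,4R,6S)-N-[(3S,4R)-3,4-dihydroxy-3-{(1E,3E,5E)-7-[(2-hydroxy-5-oxocyclopent-1-en-1-yl)amino]-7-oxohepta-1,3,5-trien-1-yl}-6-oxocyclohex-1-en-1-yl]-4,6-dimethyldec-2-enamide
Conditions: Pd2(dba)3, AsPh3, DMF, 23 °C
Reagents that add atoms: none
Why: Stille coupling joins the two sp2 carbons with retention of both alkene geometries, which should give the (E,E,E)-triene under neutral conditions without protecting groups.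

Compound list
1 | 1,4-bis(trimethylsilyl)buta-1,3-diyne | C[Si](C)(C)C#CC#C[Si](C)(C)C | starting material
2 | 5-(trimethylsilyl)penta-2,4-diynal | O=CC#CC#C[Si](C)(C)C | intermediate
3 | 1-(4-methoxyphenyl)ethan-1-ol (one enantiomer; its benzylic centre is written and drawn without configuration here and in the derived ethers) | CC(O)c1ccc(OC)cc1 | starting material
4 | (2E)-3-[1-(4-methoxyphenyl)ethoxy]-5-(trimethylsilyl)pent-2-en-4-ynal | O=C/C=C(/OC(C)c1ccc(OC)cc1)C#C[Si](C)(C)C | intermediate
5 | 1,1-diphenylmethanamine | NC(c1ccccc1)c1ccccc1 | starting material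
6 | (1E,2E)-N-(diphenylmethyl)-3-[1-(4-methoxyphenyl)ethoxy]-5-(trimethylsilyl)pent-2-en-4-yn-1-imine | C(c1ccccc1)(c1ccccc1)/N=C/C=C(/OC(C)c1ccc(OC)cc1)C#C[Si](C)(C)C | intermediate
7 | (2E)-3-methoxyprop-2-enoyl chloride | CO/C=C/C(Cl)=O | starting material
8 | (1E,5E)-4-[(diphenylmethylidene)amino]-1-methoxy-6-[1-(4-methoxyphenyl)ethoxy]-8-(trimethylsilyl)octa-1,5-dien-7-yn-3-one (both C4 epimers) | CO/C=C/C(=O)C(N=C(c1ccccc1)c1ccccc1)/C=C(/OC(C)c1ccc(OC)cc1)C#C[Si](C)(C)C | intermediate (not isolated)
9 | (4R,5R)-2-[(diphenylmethylidene)amino]-5-methoxy-4-[1-(4-methoxyphenyl)ethoxy]-4-[(trimethylsilyl)ethynyl]cyclohex-2-en-1-one, present as its lithium enolate, drawn in the keto form | C(c1ccccc1)(c1ccccc1)=NC1=C[C@@](OC(C)c2ccc(OC)cc2)(C#C[Si](C)(C)C)[C@H](OC)CC1=O | intermediate (not isolated)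
10 | (4R)-2-[(diphenylmethylidene)amino]-4-[1-(4-methoxyphenyl)ethoxy]-4-[(trimethylsilyl)ethynyl]cyclohexa-2,5-dien-1-one | C(c1ccccc1)(c1ccccc1)=NC1=C[C@@](OC(C)c2ccc(OC)cc2)(C#C[Si](C)(C)C)C=CC1=O | intermediate
11 | hex-1-ene | CCCCC=C | starting material
12 | dimethyl[(2S)-2-methylhexyl]alumane | CCCC[C@H](C)C[Al](C)C | intermediate (not isolated)
13 | (4S)-4-methyloct-1-ene | CCCC[C@H](C)CC=C | intermediate
14 | [(2R,4S)-2,4-dimethyloctyl]dimethylalumane | CCCC[C@H](C)C[C@@H](C)C[Al](C)C | intermediate (not isolated)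
15 | (2R,4S)-2,4-dimethyloctan-1-ol | CCCC[C@H](C)C[C@@H](C)CO | intermediate
16 | (2R,4S)-2,4-dimethyloctanal | CCCC[C@H](C)C[C@@H](C)C=O | intermediate (not isolated)
17 | ethyl (2E,4R,6S)-4,6-dimethyldec-2-enoate | CCCC[C@H](C)C[C@@H](C)/C=C/C(=O)OCC | intermediate
18 | (2E,4R,6S)-4,6-dimethyldec-2-enoic acid | CCCC[C@H](C)C[C@@H](C)/C=C/C(=O)O | intermediate
19 | (2E,4R,6S)-4,6-dimethyldec-2-enoyl chloride | CCCC[C@H](C)C[C@@H](C)/C=C/C(Cl)=O | intermediate (not isolated)
20 | (4R)-2-amino-4-[1-(4-methoxyphenyl)ethoxy]-4-[(trimethylsilyl)ethynyl]cyclohexa-2,5-dien-1-one | NC1=C[C@@](OC(C)c2ccc(OC)cc2)(C#C[Si](C)(C)C)C=CC1=O | intermediate (not isolated)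
21 | (2E,4R,6S)-N-{(3R)-3-[1-(4-methoxyphenyl)ethoxy]-6-oxo-3-[(trimethylsilyl)ethynyl]cyclohexa-1,4-dien-1-yl}-4,6-dimethyldec-2-enamide | CCCC[C@H](C)C[C@@H](C)/C=C/C(=O)NC1=C[C@@](OC(C)c2ccc(OC)cc2)(C#C[Si](C)(C)C)C=CC1=O | intermediate
22 | (2E,4R,6S)-N-{(3R)-3-ethynyl-3-[1-(4-methoxyphenyl)ethoxy]-6-oxocyclohexa-1,4-dien-1-yl}-4,6-dimethyldec-2-enamide | CCCC[C@H](C)C[C@@H](C)/C=C/C(=O)NC1=C[C@@](OC(C)c2ccc(OC)cc2)(C#C)C=CC1=O | intermediate
23 | (2E,4R,6S)-N-[(3R)-3-ethynyl-3-hydroxy-6-oxocyclohexa-1,4-dien-1-yl]-4,6-dimethyldec-2-enamide | CCCC[C@H](C)C[C@@H](C)/C=C/C(=O)NC1=C[C@@](O)(C#C)C=CC1=O | intermediate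
24 | cyclic phenylboronate of 25 (2-phenyl-1,3,2-dioxaborolane cis-fused across C4 and C5) | CCCC[C@H](C)C[C@@H](C)/C=C/C(=O)NC1=C[C@]2(C#C)OB(c3ccccc3)O[C@@H]2CC1=O | intermediate (not isolated)
25 | (2E,4R,6S)-N-[(3R,4R)-3-ethynyl-3,4-dihydroxy-6-oxocyclohex-1-en-1-yl]-4,6-dimethyldec-2-enamide (cis-diol) | CCCC[C@H](C)C[C@@H](C)/C=C/C(=O)NC1=C[C@@](O)(C#C)[C@H](O)CC1=O | intermediate
26 | (2E,4R,6S)-N-{(3R,4R)-3,4-dihydroxy-6-oxo-3-[(E)-2-(tributylstannyl)ethenyl]cyclohex-1-en-1-yl}-4,6-dimethyldec-2-enamide | CCCC[C@H](C)C[C@@H](C)/C=C/C(=O)NC1=C[C@@](O)(/C=C/[Sn](CCCC)(CCCC)CCCC)[C@H](O)CC1=O | intermediate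
27 | cyclopentane-1,3-dione | O=C1CCC(=O)C1 | starting material
28 | 2-(hydroxyimino)cyclopentane-1,3-dione | O=C1CCC(=O)C1=NO | intermediate
29 | 2-amino-3-hydroxycyclopent-2-en-1-one hydrochloride | Cl.NC1=C(O)CCC1=O | intermediate
30 | potassium (1E,3E)-5-oxopenta-1,3-dien-1-olate (glutaconaldehyde potassium salt) | [K+].[O-]/C=C/C=C/C=O | starting material
31 | (2E,4E)-5-bromopenta-2,4-dienal | Br/C=C/C=C/C=O | intermediate
32 | (2E,4E)-5-bromopenta-2,4-dienoic acid | Br/C=C/C=C/C(=O)O | intermediate
33 | (2E,4E)-5-bromopenta-2,4-dienoyl chloride | Br/C=C/C=C/C(Cl)=O | intermediate (not isolated)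
34 | (2E,4E)-5-bromo-N-(2-hydroxy-5-oxocyclopent-1-en-1-yl)penta-2,4-dienamide | Br/C=C/C=C/C(=O)NC1=C(O)CCC1=O | intermediate
35 | (2E,4R,6S)-N-[(3S,4R)-3,4-dihydroxy-3-{(1E,3E,5E)-7-[(2-hydroxy-5-oxocyclopent-1-en-1-yl)amino]-7-oxohepta-1,3,5-trien-1-yl}-6-oxocyclohex-1-en-1-yl]-4,6-dimethyldec-2-enamide | CCCC[C@H](C)C[C@@H](C)/C=C/C(=O)NC1=C[C@@](O)(/C=C/C=C/C=C/C(=O)NC2=C(O)CCC2=O)[C@H](O)CC1=O | target

Total step count: 19
Longest linear sequence: 10 steps (steps 1, 2, 3, 4, 9, 10, 11, 12, 13, 19 from 1; equally steps 5, 6, 7, 8, 9, 10, 11, 12, 13, 19 from 11)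

Steps most likely to fail

Step 4 (proposed new method). The delocalised anion may be acylated at the wrong terminus, the second ring closure may run through the diphenyl-substituted carbon to a dihydropyridine instead of through C4, or the auxiliary may discriminate the two faces of C4 only weakly. The fallback gives up the annulation and uses dearomatisation chemistry that is established for this compound class. It sets out from acid chloride 19 and returns to the route at diol 25. Acid chloride 19 acylates 2,5-dimethoxyaniline (pyridine, CH2Cl2) to the anilide F1. Oxidation with PhI(OAc)2 in MeOH gives the quinone monoketal F2. Weitz–Scheffer epoxidation of the unsubstituted enone double bond under cinchona phase-transfer catalysis (tBuOOH, NaOH, N-benzylcinchonidinium or N-benzylcinchoninium chloride, toluene; whichever pseudo-enantiomeric salt delivers the drawn configuration) gives the epoxide F3. Ethynylmagnesium bromide adds to the ketone anti to the epoxide and gives the ethynyl carbinol F4 with the hydroxyl cis to the epoxide oxygen. Aqueous trifluoroacetic acid unmasks the ketone to the epoxy quinol F5. SmI2 (THF–MeOH, −78 °C) cleaves the C6–O bond of the α,β-epoxy ketone and gives 25.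

Step 12. The oxa-Michael addition may be reversible, so that the C5 oxygen is lost again by retro-addition when the boronate is released, or the tethered oxygen may add to C3. The fallback delivers the oxygen from a carbon tether instead; it sets out from 23 and returns at 25. Quinol 23 with 4-methoxybenzaldehyde and cat. KOtBu (THF, 0 °C) forms a hemiacetal alkoxide that adds to C5 and gives the cis-fused 4-methoxybenzylidene acetal F6. 80% aqueous AcOH (23 °C) then hydrolyses the acetal to 25.

Step 3. The primary amine may displace the alkoxy group at the β-carbon (vinylogous transamination) instead of condensing with the aldehyde. The fallback avoids a free amine; it sets out from 4 and returns at 6. Azidodiphenylmethane and PPh3 (THF, 23 °C, Staudinger reaction) give the iminophosphorane F7, which condenses with aldehyde 4 in an aza-Wittig reaction to give 6.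

Further compounds
F1 | step 4 | (2E,4R,6S)-N-(2,5-dimethoxyphenyl)-4,6-dimethyldec-2-enamide | CCCC[C@H](C)C[C@@H](C)/C=C/C(=O)Nc1cc(OC)ccc1OC
F2 | step 4 | (2E,4R,6S)-N-(6,6-dimethoxy-3-oxocyclohexa-1,4-dien-1-yl)-4,6-dimethyldec-2-enamide | CCCC[C@H](C)C[C@@H](C)/C=C/C(=O)NC1=CC(=O)C=CC1(OC)OC
F3 | step 4 | epoxide of F2 at the unsubstituted enone double bond, enantiomer as drawn | CCCC[C@H](C)C[C@@H](C)/C=C/C(=O)NC1=CC(=O)[C@@H]2O[C@@H]2C1(OC)OC
F4 | step 4 | ethynyl carbinol from F3, hydroxyl cis to the epoxide oxygen, ketone still as dimethyl ketal | CCCC[C@H](C)C[C@@H](C)/C=C/C(=O)NC1=C[C@@](O)(C#C)[C@@H]2O[C@@H]2C1(OC)OC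
F5 | step 4 | 2-amido-5,6-epoxy-4-ethynyl-4-hydroxycyclohex-2-en-1-one bearing the (2E,4R,6S)-4,6-dimethyldec-2-enoyl group, epoxide cis to the C4 hydroxyl | CCCC[C@H](C)C[C@@H](C)/C=C/C(=O)NC1=C[C@@](O)(C#C)[C@@H]2O[C@@H]2C1=O
F6 | step 12 | 4-methoxybenzylidene acetal of 25, dioxolane cis-fused across C4 and C5 | CCCC[C@H](C)C[C@@H](C)/C=C/C(=O)NC1=C[C@]2(C#C)OC(c3ccc(OC)cc3)O[C@@H]2CC1=O
F7 | step 3 | N-(diphenylmethyl)-P,P,P-triphenylphosphine imide | C(c1ccccc1)(c1ccccc1)N=P(c1ccccc1)(c1ccccc1)c1ccccc1
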